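(The data were generated by integration from invented constants; noise was put on by code.)

To whoever takes the bench: the reading comes at 80 min, and by then I expected these flasks to hold target, isomer of the product and both side products, with target still slowly sinking.

| flask | starting material | remark | time |
|---|---|---|---|
| gamma | 0.32 M | run made earlier |  |
| delta | 1.7 M | run made earlier |  |
| Tuesday's | 0.80 M |  | 80 min |
| Sunday's | 2.0 M |  | 80 min |
| Monday's | 0.60 M |  | 80 min |
| Thursday's | 1.5 M |  | 80 min |
| Wednesday's | 2.7 M |  | 80 min |

- gamma (time / min: target / %): 6.00: 63; 12.0: 62; 15.0: 61; 25.0: 56; 30.0: 56; 40.0: 53
- delta (time / min: target / %): 3.00: 48; 5.00: 45; 8.00: 46; 12.0: 42; 15.0: 43; 25.0: 40; 40.0: 38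

(readings scatter by 1.5 percentage points)

- percent here means starting material units held: one side product B counts as two
- the numbers in the tables scatter by 1.5 percentage points (one standard deviation)
- steps thought possible: target <-> isomer of the product; starting material -> target; starting material + target -> side product B; starting material -> side product A

- ranking by amount of target, in percent of the starting material charged, from high to low, at 80 min (Tuesday's / Sunday's / Monday's / Thursday's / Wednesday's)
- the amount of target, in percent of the starting material charged of the flask you put first, at 80 min
- the amount of target, in percent of the starting material charged of the flask you put last, at 80 min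

In both earlier runs target was falling from early on, so I took as the zero of my scale the plain case in which it loses the same fraction of itself per minute whatever the charge. Gamma went from 63% to 53% of its charge, which gave 0.00508 /min. Delta went from 48% to 38%, which gave 0.00631 /min. With a scatter of 1.5 percentage points I carried their mean, 0.00570 /min: the drift rate, an apparent first-order constant for the fraction of target lost per minute.

From 40.0 min to 80 min it keeps a fraction 0.796 of the target. Gamma's last reading then stood for 42.2% at 80 min and delta's for 30.3%. So I put Monday's, charged above gamma, below the first figure, and Wednesday's, charged above delta, below the second. I left word not to move the reading from 80 min: in my reckoning the drift rate took 20.4% of the target over the last 40.0 min before it.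

The forecast gave Monday's > Tuesday's > Thursday's > Sunday's > Wednesday's, with 42% first and 29% last, holding that “the target slowly isomerises in both runs” and applying a factor of 0.69.

Monday's gave 38.6% and Wednesday's 24.4%, in the order Monday's > Tuesday's > Thursday's > Sunday's > Wednesday's.

    target ⇌ isomer of the product (K = 2.70, k = 0.00670 /min)
    starting material → target (k = 0.860 /min)
    starting material + target → side product B (k = 0.490 /M/min)
    starting material → side product A (k = 0.280 /min)

Side product B stood at 15.3% in Monday's and 41.3% in Wednesday's at 80.0 min, the same as at 40.0 min. Monday's held 48.3% target at 40.0 min, and the drift rate carried that to 38.5%, against 38.6% in the flask. Wednesday's held 30.5% at 40.0 min, which the same rate carried to 24.3%, against 24.4% in the flask.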